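The earlier runs and the new flask were computed for substances that don't exist.

Which flask holds the most target after 8.0 min: Thursday's, kept warm, Saturday's, kept cold, or Sunday's, warmed halfway?

| setting | delta | beta | alpha | Sunday's | Saturday's | Thursday's |
|---|---|---|---|---|---|---|
| starting material | 0.070 M | 0.11 M | 0.050 M | 0.050 M | 0.050 M | 0.050 M |
| first nucleophile | 4 equiv | 4 equiv | 4 equiv | 4.00 equiv | 4.00 equiv | 4.00 equiv |
| second nucleophile | 1.3 equiv | 1.3 equiv | 2 equiv | 1.30 equiv | 1.30 equiv | 1.30 equiv |
| temperature | −12 °C | 4 °C | −12 °C |  | −20 °C | 10 °C |
| remark | run made earlier | run made earlier | run made earlier | at −20 °C until 4.0 min, from then on at 10 °C |  |  |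
| time |  |  |  | 8.0 min | 8.0 min | 8.0 min |

- delta (time / min: target / %, starting material / %): 1.33: 6.4, 50.7; 2.50: 9.2, 34.1; 4.00: 10.8, 28.9; 5.00: 11.9, 24.5
- beta (time / s: target / %, starting material / %): 25.0: 8.4, 32.2; 50.0: 9.3, 20.6; 80.0: 15.3, 16.9; 90.0: 16.2, 16.1
- alpha (time / min: target / %, starting material / %): 1.33: 6.0, 55.6; 2.50: 8.3, 37.0; 4.00: 9.3, 28.8; 5.00: 11.1, 25.2

(each reading ± 1 percentage point)



- the best flask by amount of target, in percent of the starting material charged; "all alike" if 1.5 percentage points covers them all (Sunday's / Saturday's / Thursday's / all alike)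
- amount of target at the end, in percent of the starting material charged, Sunday's
- amount of target at the end, in percent of the starting material charged, Saturday's
- amount of target at the end, in percent of the starting material charged, Thursday's

I began with the fraction of starting material left. For a first-order loss with rate constant k, the fraction left after time t is f = exp(−kt). It falls by the same share in each equal interval.

The beta run did not hold to a single k. It gave 1.07 min⁻¹ over its first interval, and later it slowed. So I defined k_t, the tail constant, as the apparent first-order rate constant of the late stretch. From 50.0 s to 90.0 s it came to 0.370 min⁻¹, which is slower than the first interval. It rests on two readings, so it is rough. The delta run, which was colder, gave 0.132 min⁻¹ from 2.50 min to 5.00 min, a smaller value.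

I then used beta as a stand-in for Thursday's flask. Its last reading, 16.1%, decayed at k_t to the end, left 1.46%. For Sunday's flask I took delta's reading at 4.0 min, 28.9%, and gave it the warm stretch at k_t, which left 6.59%. Both stand-ins are crude: Sunday's cold stretch is colder than delta, and its warm stretch is warmer than beta. Saturday's flask, colder than delta, should stay above delta's decay, 16.5%. Since target rose as starting material fell in every run, I expected Thursday's to hold the most and Saturday's the least.

The forecast named Thursday's as best, with 38% there, 27% in Sunday's and 10% in Saturday's, on the ground that “eight warm minutes give the most target”.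

The flasks gave 41.5% in Thursday's, 34.0% in Sunday's and 9.11% in Saturday's, so Thursday's led. Starting material left was 1.73% in Thursday's against my 1.46%, and 5.86% in Sunday's against my 6.59%. Saturday's kept 32.6%, more than 16.5%.

    starting material → intermediate (k = 4.27 × 10⁻⁴ s⁻¹, Ea = 70.0 kJ mol⁻¹)
    first nucleophile + intermediate → target (k = 4.13 M⁻¹ s⁻¹, Ea = 41.0 kJ mol⁻¹)
    second nucleophile + intermediate → other capture product (k = 0.725 M⁻¹ s⁻¹, Ea = 43.0 kJ mol⁻¹)
    intermediate → solvolysis product (k = 0.141 s⁻¹, Ea = 66.0 kJ mol⁻¹)
    2 starting material → homo dimer (k = 0.0128 M⁻¹ s⁻¹, Ea = 57.0 kJ mol⁻¹)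
    starting material ⇌ dormant form (K = 1.40, k = 0.00200 s⁻¹, Ea = 71.0 kJ mol⁻¹, ΔH = 2.00 kJ mol⁻¹)
    (constants at −20 °C)

A neighbour of Sunday's flask took 16.0 equiv of first nucleophile, with its other charges and the time held. I carried k_t over unchanged, so I reckoned the same 6.59% left. The neighbour left 5.86%, the same as Sunday's 5.86%. The fraction left showed how much had gone, but not where it went. Solvolysis product stood at 6.54% against 18.8% in Sunday's, and target reached 47.7%.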